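The route rests on disconnecting the C5–C6 bond and the C5–O bond of the cyclopenta[c]pyridine (numbered N2, C3, C4, C4a, C5, C6, C7, C7a, C1). These converge on C5, which with C6 forms the pair of adjacent fully substituted carbons of the five-membered ring (C5: OH, CO2Me, C4a; C6: Me, OAc, C7). A rhodium carbenoid from a 4-pyridyl diazoacetate captures an enantiopure γ-acetoxy allylic alcohol; the oxonium ylide rearranges [2,3], creating both bonds and both stereocentres at once and leaving a propenyl group as the latent C7 carbonyl. The precursors are a 5-bromo-2-chloropyridin-4-yl diazoester and (S,E)-4-hydroxypent-2-en-2-yl acetate; ring closure and a dienyl Stille coupling follow.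

Key step: step 5

Assumption: Rh2(S-DOSP)4 is taken, by analogy with aryldiazoacetates in this reaction, to give the 2R centre of 9; because C3 is fixed by the carbinol alone, a wrong sense would appear as the C2 epimer and would be cured by the mirror-image catalyst Rh2(R-DOSP)4 with no other change.

Step 1
Reactants: 1 5-bromo-2-chloro-4-methylpyridine; 2 dimethyl carbonate
Product: 3 methyl 2-(5-bromo-2-chloropyridin-4-yl)acetate
Conditions: LiN(SiMe3)2 (2.2 equiv), THF, −78 → 0 °C; aq NH4Cl
Reagents that add atoms: none
Why: Lateral metalation followed by Claisen-type C-acylation: the methyl group at the 4-position of the halogenated pyridine is the most acidic site, the silylamide base is too weak to metalate the ring or to set off halogen migration, and the second equivalent of base stores the product as its enolate so that acylation stops after one ester group.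

Step 2
Reactants: 3 methyl 2-(5-bromo-2-chloropyridin-4-yl)acetate
Product: 4 methyl 2-(5-bromo-2-chloropyridin-4-yl)-2-diazoacetate
Conditions: 4-acetamidobenzenesulfonyl azide, DBU, MeCN, 0 °C → rt
Reagents that add atoms: 4-acetamidobenzenesulfonyl azide, CC(=O)Nc1ccc(cc1)S(=O)(=O)N=[N+]=[N-]
Why: Regitz diazo transfer: DBU deprotonates the CH2 group activated by the ester and the electron-poor pyridine, the enolate attacks the terminal azide nitrogen and loss of the sulfonamide leaves the donor/acceptor diazoester, which sits at the 4-position and therefore cannot cyclize onto the ring nitrogen.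

Step 3
Reactants: 5 pentane-2,4-dione (acetylacetone)
Product: 6 (E)-4-oxopent-2-en-2-yl acetate
Conditions: AcCl, Et3N, CH2Cl2, 0 °C → rt; E isomer isolated by distillation
Reagents that add atoms: acetyl chloride, CC(Cl)=O
Why: O-Acylation of the β-diketone enolate (enol ester formation): with a non-chelating ammonium counter-ion the enolate should react from its extended form so that the acetoxy group ends trans to the acetyl group, which is also the geometry with the smaller dipole repulsion, and the E assignment is to be confirmed by NOE before the material is used.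

Step 4
Reactants: 6 (E)-4-oxopent-2-en-2-yl acetate
Product: 7 (2E,4S)-4-hydroxypent-2-en-2-yl acetate
Conditions: (R)-2-methyl-CBS-oxazaborolidine (15 mol %), catecholborane, toluene, −78 °C; MeOH quench, pH 7 buffer, Et3N-deactivated SiO2
Reagents that add atoms: none
Why: Corey–Bakshi–Shibata reduction: the boron-bound ketone presents its alkenyl group as the large and its methyl group as the small substituent, so the (R)-catalyst should deliver hydride to the face that gives the S carbinol, catecholborane at −78 °C should spare the enol ester and the C=C bond, and the E geometry keeps the new hydroxyl group out of reach of the acetyl group.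

Step 5
Reactants: 4 methyl 2-(5-bromo-2-chloropyridin-4-yl)-2-diazoacetate; 7 (2E,4S)-4-hydroxypent-2-en-2-yl acetate
Product: 9 methyl (2R,3R,4E)-3-acetoxy-2-(5-bromo-2-chloropyridin-4-yl)-2-hydroxy-3-methylhex-4-enoate, via oxonium ylide 8 (not isolated)
Conditions: Rh2(S-DOSP)4 (1 mol %), pentane/PhCF3, 0 °C; 4 (1.3 equiv) added over 3 h to 7
Reagents that add atoms: none
Why: Rh2(S-DOSP)4 (a divalent-rhodium tetraprolinate) expels N2 from 4 to give a donor/acceptor rhodium carbenoid, the hydroxyl oxygen of 7 adds to the carbenoid carbon to give the rhodium-associated oxonium ylide 8, and 8 rearranges by a [2,3]-sigmatropic shift through a five-membered envelope in which that carbon bonds to the acetoxy-bearing alkene carbon while the allylic C–O bond breaks, so that the former hydroxyl oxygen becomes the tertiary alcohol and the E-propenyl group appears. The closest known reaction type is the dirhodium tetraprolinate-catalysed tandem ylide formation/[2,3]-rearrangement of methyl aryldiazoacetates with enantioenriched secondary allylic alcohols, applied here to a halogenated pyridyl donor and to an allylic alcohol whose alkene terminus carries an acetoxy group. No ring is closed. C3 of 9 (C6 of the target) is set by suprafacial transfer of the S carbinol chirality: allylic 1,3-strain with the cis-methyl group holds the carbinol hydrogen in the alkene plane, the new bond forms on the alkene face from which oxygen departs, and the E alkene therefore delivers the 3R centre with the acetoxy group already in place. C2 of 9 (C5 of the target) is set by the chiral catalyst, which determines the face of the carbenoid carbon that is captured by oxygen and then bonded to the allyl terminus, the S catalyst being chosen for the 2R centre. The step needs rearrangement to win over formal O–H insertion and cyclopropanation, which should be secured by the secondary carbinol and the methyl- and acetoxy-substituted terminus (both stabilize the allyl fragment as the C–O bond breaks), by the trisubstituted alkene being too hindered for the bulky carbenoid, and by the 2-chloro group, which makes the pyridine nitrogen too weakly basic to block the rhodium sites.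

Step 6
Reactants: 9 methyl (2R,3R,4E)-3-acetoxy-2-(5-bromo-2-chloropyridin-4-yl)-2-hydroxy-3-methylhex-4-enoate
Product: 11 methyl (2R,3S)-3-acetoxy-2-(5-bromo-2-chloropyridin-4-yl)-2-hydroxy-3-methyl-4-oxobutanoate, via secondary ozonide 10 (not isolated)
Conditions: O3, CH2Cl2, −78 °C; then PPh3, −78 °C → rt; used crude
Reagents that add atoms: ozone, [O-][O+]=O
Why: Ozonolysis with reductive work-up: ozone adds to the only C=C bond (the halogenated pyridine is inert at −78 °C), the Criegee sequence gives ozonide 10 and PPh3 reduces it to the aldehyde, whose two neighbouring stereocentres are fully substituted and cannot epimerize (the descriptor at the acetoxy carbon changes from R to S only through the priority rules).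

Step 7
Reactants: 11 methyl (2R,3S)-3-acetoxy-2-(5-bromo-2-chloropyridin-4-yl)-2-hydroxy-3-methyl-4-oxobutanoate
Product: 12 methyl (5R,6R)-6-acetoxy-3-chloro-5,7-dihydroxy-6-methyl-6,7-dihydro-5H-cyclopenta[c]pyridine-5-carboxylate (both C7 epimers)
Conditions: CrCl2 (6 equiv), NiCl2 (10 mol %), degassed DMF, rt → 50 °C
Reagents that add atoms: none
Why: Intramolecular Nozaki–Hiyama–Kishi reaction: zerovalent nickel formed in the flask should insert into the C–Br bond of the electron-poor pyridine in preference to the C–Cl bond, transmetalation to trivalent chromium gives an arylchromium species that adds 5-exo-trig to the adjacent aldehyde under neutral conditions compatible with the free tertiary alcohol, the ester and the acetate, and the configuration of the new carbinol C7 does not matter because it is oxidized next.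

Step 8
Reactants: 12 methyl (5R,6R)-6-acetoxy-3-chloro-5,7-dihydroxy-6-methyl-6,7-dihydro-5H-cyclopenta[c]pyridine-5-carboxylate
Product: 13 methyl (5R,6S)-6-acetoxy-3-chloro-5-hydroxy-6-methyl-7-oxo-6,7-dihydro-5H-cyclopenta[c]pyridine-5-carboxylate
Conditions: Dess–Martin periodinane, NaHCO3, CH2Cl2, 0 °C → rt
Reagents that add atoms: none
Why: Dess–Martin oxidation: only the secondary pyridylic C7 alcohol can be oxidized, the buffered non-basic medium avoids retro-aldol cleavage of the resulting β-hydroxy ketone, and C5 and C6 carry no hydrogen that could be lost (C6 becomes S only because C7 now outranks C5).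

Step 9
Reactants: 14 (S)-2-methylbutan-1-ol
Product: 16 (2E,4S)-2,4-dimethylhex-2-enal, via (S)-2-methylbutanal 15 (not isolated)
Conditions: TEMPO (10 mol %), PhI(OAc)2 (1.05 equiv), CH2Cl2, rt; then Ph3P=C(CH3)CHO (1.3 equiv), 40 °C
Reagents that add atoms: 2-(triphenylphosphoranylidene)propanal, CC(C=O)=P(c1ccccc1)(c1ccccc1)c1ccccc1
Why: Nitroxyl-catalysed oxidation stops cleanly at the aldehyde, and in the same flask the stabilized formyl ylide converts it in a Wittig reaction (promoted by the acetic acid already present) to the thermodynamically preferred E-configured 2-methyl enal, so that the volatile and enolizable α-chiral aldehyde is never isolated.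

Step 10
Reactants: 16 (2E,4S)-2,4-dimethylhex-2-enal
Product: 17 (1E,3E,5S)-1-iodo-3,5-dimethylhepta-1,3-diene
Conditions: CrCl2 (6 equiv), CHI3 (2 equiv), THF, 0 °C → rt, dark
Reagents that add atoms: iodoform, IC(I)I
Why: Takai olefination: the geminal dichromium species formed from CHI3 and divalent chromium adds to the aldehyde and eliminates to the E-iodoalkene, which should give the (1E,3E)-dienyl iodide under non-basic conditions that leave the allylic stereocentre untouched.

Step 11
Reactants: 17 (1E,3E,5S)-1-iodo-3,5-dimethylhepta-1,3-diene
Product: 19 tributyl[(1E,3E,5S)-3,5-dimethylhepta-1,3-dien-1-yl]stannane, via dienyllithium 18 (not isolated)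
Conditions: t-BuLi (2.1 equiv), Et2O, −78 °C; then Bu3SnCl, −78 °C → rt
Reagents that add atoms: tributyltin chloride, CCCC[Sn](Cl)(CCCC)CCCC
Why: Iodine–lithium exchange at −78 °C proceeds with retention of the alkene geometry and the dienyllithium 18 is trapped at carbon by Bu3SnCl, again with retention (halogen–metal exchange followed by transmetalation to tin).

Step 12
Reactants: 13 methyl (5R,6S)-6-acetoxy-3-chloro-5-hydroxy-6-methyl-7-oxo-6,7-dihydro-5H-cyclopenta[c]pyridine-5-carboxylate; 19 tributyl[(1E,3E,5S)-3,5-dimethylhepta-1,3-dien-1-yl]stannane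
Product: 20 methyl (5R,6S)-6-acetoxy-3-[(1E,3E,5S)-3,5-dimethylhepta-1,3-dien-1-yl]-5-hydroxy-6-methyl-7-oxo-6,7-dihydro-5H-cyclopenta[c]pyridine-5-carboxylate (CNP0483502.1)
Conditions: Pd(PPh3)4 (10 mol %), CuI (20 mol %), degassed DMF, 80 °C, dark
Reagents that add atoms: none
Why: Stille coupling: insertion of zerovalent palladium into the C3–Cl bond is eased by the adjacent ring nitrogen and by the C7 ketone para to it, and transmetalation and reductive elimination transfer the dienyl group with retention of both alkene geometries under neutral conditions that should spare the β-hydroxy ketone, the ester and the acetate.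

Compound list
1 | 5-bromo-2-chloro-4-methylpyridine | Cc1cc(Cl)ncc1Br | starting material
2 | dimethyl carbonate | COC(=O)OC | starting material
3 | methyl 2-(5-bromo-2-chloropyridin-4-yl)acetate | COC(=O)Cc1cc(Cl)ncc1Br | intermediate
4 | methyl 2-(5-bromo-2-chloropyridin-4-yl)-2-diazoacetate | COC(=O)C(=[N+]=[N-])c1cc(Cl)ncc1Br | intermediate
5 | pentane-2,4-dione (acetylacetone) | CC(=O)CC(C)=O | starting material
6 | (E)-4-oxopent-2-en-2-yl acetate | CC(=O)/C=C(\C)OC(C)=O | intermediate
7 | (2E,4S)-4-hydroxypent-2-en-2-yl acetate | C[C@H](O)/C=C(\C)OC(C)=O | intermediate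
8 | oxonium ylide from 4 and 7 (O-protonated allyl ether of the ester-stabilized carbanion) | C[C@H]([OH+][C-](C(=O)OC)c1cc(Cl)ncc1Br)/C=C(\C)OC(C)=O | intermediate
9 | methyl (2R,3R,4E)-3-acetoxy-2-(5-bromo-2-chloropyridin-4-yl)-2-hydroxy-3-methylhex-4-enoate | C/C=C/[C@@](C)(OC(C)=O)[C@@](O)(C(=O)OC)c1cc(Cl)ncc1Br | intermediate
10 | secondary ozonide of 9 (3-methyl-1,2,4-trioxolan-5-yl in place of the propenyl group) | CC1OOC(O1)[C@@](C)(OC(C)=O)[C@@](O)(C(=O)OC)c2cc(Cl)ncc2Br | intermediate
11 | methyl (2R,3S)-3-acetoxy-2-(5-bromo-2-chloropyridin-4-yl)-2-hydroxy-3-methyl-4-oxobutanoate | O=C[C@@](C)(OC(C)=O)[C@@](O)(C(=O)OC)c1cc(Cl)ncc1Br | intermediate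
12 | methyl (5R,6R)-6-acetoxy-3-chloro-5,7-dihydroxy-6-methyl-6,7-dihydro-5H-cyclopenta[c]pyridine-5-carboxylate (both C7 epimers) | Clc1cc2c(cn1)C(O)[C@@](C)(OC(C)=O)[C@@]2(O)C(=O)OC | intermediate
13 | methyl (5R,6S)-6-acetoxy-3-chloro-5-hydroxy-6-methyl-7-oxo-6,7-dihydro-5H-cyclopenta[c]pyridine-5-carboxylate | Clc1cc2c(cn1)C(=O)[C@@](C)(OC(C)=O)[C@@]2(O)C(=O)OC | intermediate
14 | (S)-2-methylbutan-1-ol | CC[C@H](C)CO | starting material
15 | (S)-2-methylbutanal | CC[C@H](C)C=O | intermediate
16 | (2E,4S)-2,4-dimethylhex-2-enal | CC[C@H](C)/C=C(C)/C=O | intermediate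
17 | (1E,3E,5S)-1-iodo-3,5-dimethylhepta-1,3-diene | CC[C@H](C)/C=C(C)/C=C/I | intermediate
18 | [(1E,3E,5S)-3,5-dimethylhepta-1,3-dien-1-yl]lithium | CC[C@H](C)/C=C(C)/C=C/[Li] | intermediate
19 | tributyl[(1E,3E,5S)-3,5-dimethylhepta-1,3-dien-1-yl]stannane | CC[C@H](C)/C=C(C)/C=C/[Sn](CCCC)(CCCC)CCCC | intermediate
20 | methyl (5R,6S)-6-acetoxy-3-[(1E,3E,5S)-3,5-dimethylhepta-1,3-dien-1-yl]-5-hydroxy-6-methyl-7-oxo-6,7-dihydro-5H-cyclopenta[c]pyridine-5-carboxylate | CC[C@H](C)/C=C(C)/C=C/c1cc2c(cn1)C(=O)[C@@](C)(OC(C)=O)[C@@]2(O)C(=O)OC | target

Total step count: 12 steps.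
Longest linear sequence: 7 steps (steps 1, 2, 5, 6, 7, 8 and 12).

Steps most likely to fail

Step 5. An oxygen-substituted alkene terminus has not been examined in this rearrangement. Proton transfer within the ylide (formal O–H insertion) may outrun the sigmatropic shift, and the ortho bromine may twist the pyridyl donor out of conjugation and weaken catalyst control at C2. The fallback leaves carbenoid chemistry, sets out from 4 and returns at 13, taking C6 from the chiral pool:
- 4 is oxidized with dimethyldioxirane (acetone, 0 °C) to methyl 2-(5-bromo-2-chloropyridin-4-yl)-2-oxoacetate F1.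
- (R)-Lactic acid and pivalaldehyde are condensed (TsOH, pentane, water separator) to the cis acetal (2R,5R)-2-tert-butyl-5-methyl-1,3-dioxolan-4-one F2.
- The lithium enolate of F2 (LiN(i-Pr)2, THF, −78 °C) adds to the keto group of F1 anti to the tert-butyl group (self-regeneration of the lactate stereocentre, which fixes C6). The aldolate is silylated in the flask with Me3SiCl to give methyl (2R)-2-(5-bromo-2-chloropyridin-4-yl)-2-[(2R,4S)-2-tert-butyl-4-methyl-5-oxo-1,3-dioxolan-4-yl]-2-(trimethylsilyloxy)acetate F3. The C5 epimer is removed by chromatography, since the acetal does not control that centre reliably.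
- Bromine–magnesium exchange on F3 (i-PrMgCl·LiCl, THF, −40 → 0 °C) starts a Parham cyclization onto the dioxolanone carbonyl. This closes the five-membered ring, expels pivalaldehyde and leaves the C6 magnesium alkoxide, which is acetylated in the same flask (Ac2O, DMAP) to methyl (5R,6S)-6-acetoxy-3-chloro-6-methyl-7-oxo-5-(trimethylsilyloxy)-6,7-dihydro-5H-cyclopenta[c]pyridine-5-carboxylate F4.
- HF·pyridine (THF, 0 °C) removes the silyl group and gives 13.

Step 7. Insertion of nickel into the hindered C–Br bond may be slow. Insertion into the activated C–Cl bond, reduction of the α-acetoxy aldehyde by divalent chromium, or migration of the acetyl group to the new chromium alkoxide could then compete. The fallback sets out from 9 and returns at 13, bypassing steps 6 to 8. 9 is cyclized by a 5-exo-trig Mizoroki–Heck reaction (Pd(OAc)2, P(o-tol)3, KOAc, Bu4NBr, DMF, 80 °C). The arylpalladium bromide adds across the propenyl group, and β-hydride elimination with hydridopalladium-mediated equilibration should give the conjugated exocyclic alkene methyl (5R,6R)-6-acetoxy-3-chloro-7-ethylidene-5-hydroxy-6-methyl-6,7-dihydro-5H-cyclopenta[c]pyridine-5-carboxylate F5 (either alkene geometry serves). Ozonolysis of F5 (O3, CH2Cl2, −78 °C; then PPh3) gives 13 directly.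

Step 4. Hydride delivery may be poorly face-selective because the cis-methyl group forces the enone out of the conformation the catalyst discriminates best. Conjugate reduction or hydroboration of the electron-rich C=C bond may intervene, and the product may undergo allylic transposition or lose acetic acid on acidic contact. The fallback replaces asymmetric reduction by resolution, sets out from 6 and returns at 7. Luche reduction of 6 (NaBH4, CeCl3·7H2O, MeOH, −78 °C) gives racemic (E)-4-hydroxypent-2-en-2-yl acetate F6. Kinetic resolution with Candida antarctica lipase B and vinyl acetate (hexane, rt) should acetylate the R enantiomer, as expected from the usual empirical model for secondary alcohols, to (2E,4R)-pent-2-ene-2,4-diyl diacetate F7. The unreacted S alcohol 7 is separated by chromatography on Et3N-deactivated SiO2 and carried into step 5.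

Further compounds
F1 | step 5 | methyl 2-(5-bromo-2-chloropyridin-4-yl)-2-oxoacetate | COC(=O)C(=O)c1cc(Cl)ncc1Br
F2 | step 5 | (2R,5R)-2-tert-butyl-5-methyl-1,3-dioxolan-4-one | C[C@H]1O[C@@H](C(C)(C)C)OC1=O
F3 | step 5 | methyl (2R)-2-(5-bromo-2-chloropyridin-4-yl)-2-[(2R,4S)-2-tert-butyl-4-methyl-5-oxo-1,3-dioxolan-4-yl]-2-(trimethylsilyloxy)acetate | C[C@@]1([C@@](O[Si](C)(C)C)(C(=O)OC)c2cc(Cl)ncc2Br)O[C@@H](C(C)(C)C)OC1=O
F4 | step 5 | methyl (5R,6S)-6-acetoxy-3-chloro-6-methyl-7-oxo-5-(trimethylsilyloxy)-6,7-dihydro-5H-cyclopenta[c]pyridine-5-carboxylate | Clc1cc2c(cn1)C(=O)[C@@](C)(OC(C)=O)[C@@]2(O[Si](C)(C)C)C(=O)OC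
F5 | step 7 | methyl (5R,6R)-6-acetoxy-3-chloro-7-ethylidene-5-hydroxy-6-methyl-6,7-dihydro-5H-cyclopenta[c]pyridine-5-carboxylate | Clc1cc2c(cn1)C(=CC)[C@@](C)(OC(C)=O)[C@@]2(O)C(=O)OC
F6 | step 4 | racemic (E)-4-hydroxypent-2-en-2-yl acetate | CC(O)/C=C(\C)OC(C)=O
F7 | step 4 | (2E,4R)-pent-2-ene-2,4-diyl diacetate | C[C@@H](OC(C)=O)/C=C(\C)OC(C)=O
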